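**Plan**

- Numbering (briarane): ten-membered ring C1–C10, ring A = C1/C10–C14, lactone C7–O–C19(=O)–C17–C8. Retrosynthetic cuts, in order: MOM ether, acetates and the C11 methyl (back to a C11 ketone); C9–C10 (aldol), which opens the ten-membered ring; then C4–C5, C6–C7 and O7–C19 together.
- Enabling feature: C5(CH3)=C6 is a Z alkene whose cis substituents are C4 and the lactone carbinol C7, i.e. a propyne unit that has taken up C4 and C7 on one side. C7–O is the ring oxygen of the γ-lactone C7–O–C19–C17–C8, so a C7 alkoxide can acylate itself at C19.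
- Forward: ring A by Diels–Alder and side-chain work to iodide 13 (steps 1–10); lactone half 20 from an oxazolidinone imide (steps 11–15); step 16 joins 13, propyne and 20 and closes the lactone; step 19 closes the ten-membered ring; steps 20–24 add the C11 methyl and set the acetates.
- Stereochemistry: C1 from the catalysed cycloaddition; C2 from the allylborane; C12 from the oxazaborolidine reduction; C17 from the auxiliary; C8 from a chelate-controlled vinyl addition; C7 from chelation at O8 in step 16; C9/C10 from the chair aldol of the ring enolate; C11 by addition trans to O12; Z alkene from syn carbocupration.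

Key step: step 16

Assumption: the (R,R)-salen catalyst of step 1 (salen = N,N′-bis(3,5-di-tert-butylsalicylidene)cyclohexane-1,2-diamine dianion) and the (S)-oxazaborolidine of step 6 are taken to give the configurations drawn; if either sense proves opposite, the mirror-image catalyst is used.

**Route**

Step 1
Reactants: 1 methacrolein; 2 (E)-1-(dimethylamino)-3-(tert-butyldimethylsilyloxy)buta-1,3-diene
Product: 4 (R)-1-methyl-4-oxocyclohex-2-ene-1-carbaldehyde, via cycloadduct 3 (not isolated)
Conditions: [(R,R)-salen]CrSbF6 (5 mol %), 4 Å MS, CH2Cl2, −40 °C; then aq HF, MeCN, 0 °C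
Reagents that add atoms: none
Why: Catalytic enantioselective Diels–Alder reaction in which the amino-bearing diene terminus bonds to the methyl-bearing carbon of the enal, the chromium–salen Lewis acid shields one face of the bound aldehyde to set the quaternary C1, and HF then unmasks the enone by silyl cleavage and β-elimination of dimethylamine.

Step 2
Reactants: 4 (R)-1-methyl-4-oxocyclohex-2-ene-1-carbaldehyde
Product: 5 (4R)-4-[(1R)-1-hydroxybut-3-en-1-yl]-4-methylcyclohex-2-en-1-one
Conditions: (+)-Ipc2B(allyl), Et2O, −78 °C; then HOCH2CH2NH2, rt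
Reagents that add atoms: (+)-B-allyldiisopinocampheylborane (antipode made from (−)-α-pinene), C=CCB([C@H]1C[C@H]2C[C@@H]([C@@H]1C)C2(C)C)[C@H]1C[C@H]2C[C@@H]([C@@H]1C)C2(C)C
Why: Brown allylation, in which the allylborane should add through a chair transition state to the aldehyde far faster than to the enone carbonyl and fix C2 as (R) by reagent control, the amino-alcohol work-up avoiding alkaline peroxide that would epoxidise the enone (one allyl carbon is excised in step 8).

Step 3
Reactants: 5 homoallylic alcohol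
Product: 6 (4R)-4-[(1R)-1-(tert-butyldimethylsilyloxy)but-3-en-1-yl]-4-methylcyclohex-2-en-1-one
Conditions: TBSOTf, 2,6-lutidine, CH2Cl2, −78 °C
Reagents that add atoms: tert-butyldimethylsilyl triflate, CC(C)(C)[Si](C)(C)OS(=O)(=O)C(F)(F)F
Why: Silylation of a hindered secondary alcohol with a silyl triflate and a hindered pyridine is routine and covers O2 before the base and Lewis acid steps.

Step 4
Reactants: 6 silyl ether enone
Product: 7 (4S)-4-[(1R)-1-(tert-butyldimethylsilyloxy)but-3-en-1-yl]-2-hydroxy-4-methylcyclohexa-2,5-dien-1-one (diosphenol)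
Conditions: KOt-Bu, O2, t-BuOH/THF, 0 °C; aq NH4Cl
Reagents that add atoms: dioxygen, O=O
Why: Base-mediated autoxidation of a ketone enolate, in which the enone can enolise only toward C11, the enolate is hydroperoxidised and dehydrated to the 11,12-dione, and this tautomerises toward C10 (its only α-hydrogens) to the stable diosphenol.

Step 5
Reactants: 7 diosphenol
Product: 8 (9R)-9-[(1R)-1-(tert-butyldimethylsilyloxy)but-3-en-1-yl]-9-methyl-1,4-dioxaspiro[4.5]dec-7-en-6-one
Conditions: (TMSOCH2)2, TMSOTf (cat.), CH2Cl2, −78 → −20 °C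
Reagents that add atoms: 1,2-bis(trimethylsilyloxy)ethane, C[Si](C)(C)OCCO[Si](C)(C)C
Why: Acid-catalysed ketalisation with a bis-silylated glycol, which should take place at the non-conjugated and more electrophilic C11 carbonyl of the dione tautomer and leave C12 as the enone carbonyl, as in the mono-ketalisation of cyclohexane-1,2-dione.

Step 6
Reactants: 8 ketal enone
Product: 9 (6R,9R)-9-[(1R)-1-(tert-butyldimethylsilyloxy)but-3-en-1-yl]-9-methyl-1,4-dioxaspiro[4.5]dec-7-en-6-ol
Conditions: (S)-Me-CBS oxazaborolidine (0.2 equiv), catecholborane, toluene, −78 °C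
Reagents that add atoms: none
Why: Corey–Bakshi–Shibata reduction, in which the fully substituted ketal carbon acts as the large and the vinyl carbon as the small substituent so that hydride delivery under catalyst control should give (R)-C12, while catecholborane at low temperature leaves both alkenes untouched.

Step 7
Reactants: 9 allylic alcohol
Product: 10 (6R,9R)-6-(tert-butyldimethylsilyloxy)-9-[(1R)-1-(tert-butyldimethylsilyloxy)but-3-en-1-yl]-9-methyl-1,4-dioxaspiro[4.5]dec-7-ene
Conditions: TBSOTf, 2,6-lutidine, CH2Cl2, −78 → 0 °C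
Reagents that add atoms: tert-butyldimethylsilyl triflate, CC(C)(C)[Si](C)(C)OS(=O)(=O)C(F)(F)F
Why: Silyl triflate silylation as in step 3 protects O12, and the dioxolane should tolerate the buffered low-temperature conditions.

Step 8
Reactants: 10 bis-silyl ether
Product: 11 (3R)-3-(tert-butyldimethylsilyloxy)-3-[(6R,9R)-6-(tert-butyldimethylsilyloxy)-9-methyl-1,4-dioxaspiro[4.5]dec-7-en-9-yl]propanal
Conditions: OsO4 (2 mol %), NaIO4, 2,6-lutidine, dioxane/H2O, rt
Reagents that add atoms: sodium periodate (terminal oxidant, oxygen passed on through OsO4), [Na+].[O-]I(=O)(=O)=O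
Why: Lemieux–Johnson oxidation, in which OsO4 should dihydroxylate the unhindered monosubstituted alkene in preference to the ring alkene (cis-disubstituted, flanked by a quaternary and a silyloxy carbon) and periodate cleaves the diol to the C4 aldehyde with loss of the extra carbon.

Step 9
Reactants: 11 aldehyde
Product: 12 (3R)-3-(tert-butyldimethylsilyloxy)-3-[(6R,9R)-6-(tert-butyldimethylsilyloxy)-9-methyl-1,4-dioxaspiro[4.5]dec-7-en-9-yl]propan-1-ol
Conditions: NaBH4, MeOH, 0 °C
Reagents that add atoms: none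
Why: Borohydride reduction of an aldehyde, to which the ketal and silyl ethers are inert.

Step 10
Reactants: 12 primary alcohol
Product: 13 (6R,9R)-6-(tert-butyldimethylsilyloxy)-9-[(1R)-1-(tert-butyldimethylsilyloxy)-3-iodopropyl]-9-methyl-1,4-dioxaspiro[4.5]dec-7-ene (C4 iodide)
Conditions: I2, PPh3, imidazole, CH2Cl2, 0 °C
Reagents that add atoms: iodine, II
Why: Appel-type iodination of a primary alcohol, with imidazole buffering the acid-labile ketal and silyl ethers.

Step 11
Reactants: 14 (R)-4-benzyl-3-propionyloxazolidin-2-one; 15 (tert-butyldimethylsilyloxy)acetaldehyde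
Product: 16 (4R)-4-benzyl-3-[(2R,3R)-4-(tert-butyldimethylsilyloxy)-3-hydroxy-2-methylbutanoyl]oxazolidin-2-one
Conditions: n-Bu2BOTf, i-Pr2NEt, CH2Cl2, −78 → 0 °C; then MeOH, pH 7 buffer, H2O2
Reagents that add atoms: none
Why: Evans syn-aldol reaction, in which the Z boron enolate of the (R)-benzyl imide adds through a chair transition state with opposed dipoles to set C17 as (R) (the carbinol centre is removed in step 12).

Step 12
Reactants: 16 aldol adduct
Product: 17 (4R)-4-benzyl-3-[(2R)-4-(tert-butyldimethylsilyloxy)-2-methyl-3-oxobutanoyl]oxazolidin-2-one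
Conditions: Dess–Martin periodinane (DMP), NaHCO3, CH2Cl2, 0 °C → rt
Reagents that add atoms: none
Why: Dess–Martin oxidation of a β-hydroxy imide gives the β-keto imide, whose C17 hydrogen is held in the imide plane by allylic strain and so should not epimerise.

Step 13
Reactants: 17 β-keto imide
Product: 18 (4R)-4-benzyl-3-[(2R,3R)-3-hydroxy-2-methyl-3-{[(tert-butyldimethylsilyl)oxy]methyl}pent-4-enoyl]oxazolidin-2-one
Conditions: MgBr2·OEt2, CH2Cl2, −78 °C; vinylMgBr (THF), −78 °C; AcOH quench
Reagents that add atoms: vinylmagnesium bromide, C=C[Mg]Br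
Why: Chelation-controlled Grignard addition, in which magnesium bridges the ketone and the imide acyl oxygen and the vinyl group should add to the ketone face opposite the C17 methyl, giving the tertiary carbinol C8 with the C17 methyl and O8 in the relationship the lactone needs (the silyl ether does not compete for the metal).

Step 14
Reactants: 18 tertiary alcohol
Product: 19 (4R)-4-benzyl-3-[(2R,3R)-3-(methoxymethoxy)-2-methyl-3-{[(tert-butyldimethylsilyl)oxy]methyl}pent-4-enoyl]oxazolidin-2-one
Conditions: MOMCl, i-Pr2NEt, n-Bu4NI (cat.), ClCH2CH2Cl, 60 °C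
Reagents that add atoms: chloromethyl methyl ether, COCCl
Why: O-Alkylation of the tertiary alcohol with MOMCl and a hindered amine under iodide catalysis installs the alkoxymethyl ether that serves as the chelating group at C8.

Step 15
Reactants: 19 MOM ether
Product: 20 (4R)-4-benzyl-3-[(2R,3R)-3-formyl-3-(methoxymethoxy)-2-methyl-4-(tert-butyldimethylsilyloxy)butanoyl]oxazolidin-2-one (C7 aldehyde, C19 imide)
Conditions: O3, CH2Cl2, −78 °C; then PPh3
Reagents that add atoms: ozone, [O-][O+]=O
Why: Ozonolysis with reductive work-up cleaves the only alkene to the non-enolisable C7 aldehyde.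

Step 16
Reactants: 13 C4 iodide; 21 propyne; 20 C7 aldehyde with C19 imide
Product: 26 coupled (Z)-alkene γ-lactone, via alkyllithium 22 (not isolated), via alkylcopper 23 (not isolated), via alkenylcopper 24 (not isolated), via bromomagnesium alkoxide 25 (not isolated)
Conditions: 13, t-BuLi (2.1 equiv), Et2O/pentane, −78 °C; MgBr2·OEt2; CuBr·SMe2, Me2S/Et2O, −45 °C; 21, −25 °C, then purge; 2-thienyllithium, −78 °C; 20·MgBr2·OEt2, CH2Cl2, −78 → 0 °C; aq NH4Cl/NH3
Reagents that add atoms: none
Why: Iodine–lithium exchange and transmetalation through magnesium to copper give the alkylcopper–MgBr2 reagent 23, which adds across propyne in a syn four-centre carbometalation with carbon bonding to the methyl-bearing alkyne carbon and copper to the terminal one, so that C4 and copper (later C7) lie cis on C5=C6. 2-Thienyllithium converts the alkenylcopper into a mixed cuprate whose alkenyl ligand adds to the aldehyde of 20; the closest known reactions are the carbocupration of 1-alkynes by alkylcopper–magnesium halide reagents with electrophilic trapping and the chelation-controlled addition of cuprates to α-alkoxy aldehydes. The C7 alkoxide 25 then attacks the C19 acyl carbon of the N-acyl oxazolidinone in a 5-exo-trig acyl substitution, closing the γ-lactone C7–O–C19–C17–C8 and expelling the auxiliary. The new stereocentre C7 is controlled by a five-membered MgBr2 chelate between the aldehyde oxygen and the C8 methoxymethoxy oxygen: the alkenyl group should approach past the small CH2OTBS arm and away from the branched C17 acyl arm, which gives (7S). The step needs Z geometry (fixed by the syn addition and not by an olefination), addition to propyne and not its deprotonation (secured by ether solvent and the magnesium halide), and aldehyde-over-imide selectivity (secured by the soft cuprate), while the non-chelating silyl ether at C9 keeps the chelate at O8.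

Step 17
Reactants: 26 coupled lactone
Product: 27 C9 alcohol / C11 ketone
Conditions: p-TsOH·H2O (0.3 equiv), acetone/H2O 10:1, 40 °C
Reagents that add atoms: water, O
Why: Acid hydrolysis, in which the primary silyl ether at C9 and the dioxolane are the most labile groups while the two hindered secondary silyl ethers and the MOM ether should survive catalytic acid.

Step 18
Reactants: 27 hydroxy ketone
Product: 28 C9 aldehyde / C11 ketone
Conditions: DMP, NaHCO3, CH2Cl2, 0 °C → rt
Reagents that add atoms: none
Why: Dess–Martin oxidation of the neopentyl primary alcohol under buffered non-basic conditions gives the non-enolisable C9 aldehyde without disturbing the β,γ-unsaturated ketone.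

Step 19
Reactants: 28 keto aldehyde
Product: 29 ten-membered-ring aldol (9-hydroxy-11-ketone)
Conditions: Cy2BCl, Et3N, Et2O, −78 → 0 °C, 0.002 M; then MeOH, pH 7 buffer, H2O2
Reagents that add atoms: none
Why: Boron-mediated intramolecular aldol addition, in which soft enolisation should occur at the C10 methylene (the C12 hydrogen lies in the carbonyl plane beside the pseudoaxial silyloxy group and is shielded) and the ring-locked E enolate should add to the C9 aldehyde through a chair Zimmerman–Traxler transition state to give the 9,10-anti adduct with C9 trans to C2 on ring A, the boron aldolate blocking retro-aldol and lactone migration.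

Step 20
Reactants: 29 aldol
Product: 30 9-acetate 11-ketone
Conditions: Ac2O, pyridine, DMAP (cat.), CH2Cl2, 0 °C → rt
Reagents that add atoms: acetic anhydride, CC(=O)OC(C)=O
Why: DMAP-catalysed acylation installs the C9 acetate of the target, which also shuts off retro-aldol cleavage and migration of the lactone to O9.

Step 21
Reactants: 30 acetoxy ketone
Product: 31 11-hydroxy-11-methyl compound
Conditions: MeMgBr, CeCl3, THF, −78 °C; AcOH quench
Reagents that add atoms: methylmagnesium bromide, C[Mg]Br
Why: Organocerium 1,2-addition, in which the weakly basic methylcerium reagent should add to the hindered enolisable ketone faster than to the acetate or lactone and from the β face trans to the adjacent C12 silyloxy group (Felkin–Anh-type approach anti to the α C–O bond), giving the 11α-hydroxy-11β-methyl centre cis to O12.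

Step 22
Reactants: 31 bis-silyl ether
Product: 32 2,12-diol
Conditions: HF·pyridine, pyridine, THF, 0 → 40 °C
Reagents that add atoms: none
Why: Fluoride-mediated desilylation under buffered acidic conditions removes both secondary silyl ethers without acyl migration or lactone opening.

Step 23
Reactants: 32 diol
Product: 33 2,9,12-triacetate 8-MOM ether
Conditions: Ac2O, pyridine, DMAP (cat.), CH2Cl2, rt
Reagents that add atoms: acetic anhydride, CC(=O)OC(C)=O
Why: Acetylation of the two secondary hydroxyls, the tertiary C11 hydroxyl being too hindered to react under these conditions.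

Step 24
Reactants: 33 MOM ether
Product: 34 target (CNP0129620.2)
Conditions: Me2BBr, CH2Cl2, −78 °C; then aq NaHCO3/THF
Reagents that add atoms: none
Why: Lewis acid cleavage of the MOM ether, in which bromide opens the boron-activated acetal and the bromomethyl ether hydrolyses on work-up, frees the tertiary C8 hydroxyl while the acetates and the lactone are untouched.

**Compound list**

1 | methacrolein | CC(=C)C=O | starting material
2 | (E)-1-(dimethylamino)-3-(tert-butyldimethylsilyloxy)buta-1,3-diene | CN(C)/C=C/C(=C)O[Si](C)(C)C(C)(C)C | starting material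
3 | (1R,2S)-2-(dimethylamino)-1-methyl-4-(tert-butyldimethylsilyloxy)cyclohex-3-ene-1-carbaldehyde (endo cycloadduct) | C1CC(O[Si](C)(C)C(C)(C)C)=C[C@H](N(C)C)[C@]1(C)C=O | intermediate
4 | (R)-1-methyl-4-oxocyclohex-2-ene-1-carbaldehyde | C1CC(=O)C=C[C@]1(C)C=O | intermediate
5 | (4R)-4-[(1R)-1-hydroxybut-3-en-1-yl]-4-methylcyclohex-2-en-1-one | C1CC(=O)C=C[C@]1(C)[C@H](O)CC=C | intermediate
6 | (4R)-4-[(1R)-1-(tert-butyldimethylsilyloxy)but-3-en-1-yl]-4-methylcyclohex-2-en-1-one | C1CC(=O)C=C[C@]1(C)[C@H](O[Si](C)(C)C(C)(C)C)CC=C | intermediate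
7 | (4S)-4-[(1R)-1-(tert-butyldimethylsilyloxy)but-3-en-1-yl]-2-hydroxy-4-methylcyclohexa-2,5-dien-1-one | C1=C(O)C(=O)C=C[C@]1(C)[C@H](O[Si](C)(C)C(C)(C)C)CC=C | intermediate
8 | (9R)-9-[(1R)-1-(tert-butyldimethylsilyloxy)but-3-en-1-yl]-9-methyl-1,4-dioxaspiro[4.5]dec-7-en-6-one | C1C2(OCCO2)C(=O)C=C[C@]1(C)[C@H](O[Si](C)(C)C(C)(C)C)CC=C | intermediate
9 | (6R,9R)-9-[(1R)-1-(tert-butyldimethylsilyloxy)but-3-en-1-yl]-9-methyl-1,4-dioxaspiro[4.5]dec-7-en-6-ol | C1C2(OCCO2)[C@H](O)C=C[C@]1(C)[C@H](O[Si](C)(C)C(C)(C)C)CC=C | intermediate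
10 | (6R,9R)-6-(tert-butyldimethylsilyloxy)-9-[(1R)-1-(tert-butyldimethylsilyloxy)but-3-en-1-yl]-9-methyl-1,4-dioxaspiro[4.5]dec-7-ene | C1C2(OCCO2)[C@H](O[Si](C)(C)C(C)(C)C)C=C[C@]1(C)[C@H](O[Si](C)(C)C(C)(C)C)CC=C | intermediate
11 | (3R)-3-(tert-butyldimethylsilyloxy)-3-[(6R,9R)-6-(tert-butyldimethylsilyloxy)-9-methyl-1,4-dioxaspiro[4.5]dec-7-en-9-yl]propanal | C1C2(OCCO2)[C@H](O[Si](C)(C)C(C)(C)C)C=C[C@]1(C)[C@H](O[Si](C)(C)C(C)(C)C)CC=O | intermediate
12 | (3R)-3-(tert-butyldimethylsilyloxy)-3-[(6R,9R)-6-(tert-butyldimethylsilyloxy)-9-methyl-1,4-dioxaspiro[4.5]dec-7-en-9-yl]propan-1-ol | C1C2(OCCO2)[C@H](O[Si](C)(C)C(C)(C)C)C=C[C@]1(C)[C@H](O[Si](C)(C)C(C)(C)C)CCO | intermediate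
13 | (6R,9R)-6-(tert-butyldimethylsilyloxy)-9-[(1R)-1-(tert-butyldimethylsilyloxy)-3-iodopropyl]-9-methyl-1,4-dioxaspiro[4.5]dec-7-ene | C1C2(OCCO2)[C@H](O[Si](C)(C)C(C)(C)C)C=C[C@]1(C)[C@H](O[Si](C)(C)C(C)(C)C)CCI | intermediate
14 | (R)-4-benzyl-3-propionyloxazolidin-2-one | CCC(=O)N1[C@H](Cc2ccccc2)COC1=O | starting material
15 | (tert-butyldimethylsilyloxy)acetaldehyde | O=CCO[Si](C)(C)C(C)(C)C | starting material
16 | (4R)-4-benzyl-3-[(2R,3R)-4-(tert-butyldimethylsilyloxy)-3-hydroxy-2-methylbutanoyl]oxazolidin-2-one | O=C1OC[C@@H](Cc2ccccc2)N1C(=O)[C@H](C)[C@@H](O)CO[Si](C)(C)C(C)(C)C | intermediate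
17 | (4R)-4-benzyl-3-[(2R)-4-(tert-butyldimethylsilyloxy)-2-methyl-3-oxobutanoyl]oxazolidin-2-one | O=C1OC[C@@H](Cc2ccccc2)N1C(=O)[C@H](C)C(=O)CO[Si](C)(C)C(C)(C)C | intermediate
18 | (4R)-4-benzyl-3-[(2R,3R)-3-hydroxy-2-methyl-3-{[(tert-butyldimethylsilyl)oxy]methyl}pent-4-enoyl]oxazolidin-2-one | O=C1OC[C@@H](Cc2ccccc2)N1C(=O)[C@H](C)[C@](C=C)(CO[Si](C)(C)C(C)(C)C)O | intermediate
19 | (4R)-4-benzyl-3-[(2R,3R)-3-(methoxymethoxy)-2-methyl-3-{[(tert-butyldimethylsilyl)oxy]methyl}pent-4-enoyl]oxazolidin-2-one | O=C1OC[C@@H](Cc2ccccc2)N1C(=O)[C@H](C)[C@](C=C)(CO[Si](C)(C)C(C)(C)C)OCOC | intermediate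
20 | (4R)-4-benzyl-3-[(2R,3R)-3-formyl-3-(methoxymethoxy)-2-methyl-4-(tert-butyldimethylsilyloxy)butanoyl]oxazolidin-2-one | O=C1OC[C@@H](Cc2ccccc2)N1C(=O)[C@H](C)[C@](C=O)(CO[Si](C)(C)C(C)(C)C)OCOC | intermediate
21 | propyne | CC#C | starting material
22 | C4 alkyllithium derived from 13 (stereocentres as in 13) | C1C2(OCCO2)[C@H](O[Si](C)(C)C(C)(C)C)C=C[C@]1(C)[C@H](O[Si](C)(C)C(C)(C)C)CC[Li] | intermediate
23 | C4 alkylcopper (MgBr2 complex, drawn as RCu; stereocentres as in 13) | C1C2(OCCO2)[C@H](O[Si](C)(C)C(C)(C)C)C=C[C@]1(C)[C@H](O[Si](C)(C)C(C)(C)C)CC[Cu] | intermediate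
24 | (Z)-C6 alkenylcopper, C4 and Cu cis on C5=C6 (stereocentres as in 13) | C1C2(OCCO2)[C@H](O[Si](C)(C)C(C)(C)C)C=C[C@]1(C)[C@H](O[Si](C)(C)C(C)(C)C)CC/C(C)=C\[Cu] | intermediate
25 | bromomagnesium (7S)-alkoxide of the aldehyde adduct, imide intact | C1C2(OCCO2)[C@H](O[Si](C)(C)C(C)(C)C)C=C[C@]1(C)[C@H](O[Si](C)(C)C(C)(C)C)CC/C(C)=C\[C@H](O[Mg]Br)[C@@](CO[Si](C)(C)C(C)(C)C)(OCOC)[C@@H](C)C(=O)N1[C@H](Cc2ccccc2)COC1=O | intermediate
26 | coupled (Z)-C5=C6 γ-lactone: ring A with C11 dioxolane and 2,12-bis(OTBS), 8-OMOM, C9H2OTBS; 7S, other centres as in 13 and 20 | C1C2(OCCO2)[C@H](O[Si](C)(C)C(C)(C)C)C=C[C@]1(C)[C@H](O[Si](C)(C)C(C)(C)C)CC/C(C)=C\[C@@H]1OC(=O)[C@H](C)[C@]1(CO[Si](C)(C)C(C)(C)C)OCOC | intermediate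
27 | 26 with free C9 hydroxyl and C11 ketone (configuration unchanged) | C1C(=O)[C@H](O[Si](C)(C)C(C)(C)C)C=C[C@]1(C)[C@H](O[Si](C)(C)C(C)(C)C)CC/C(C)=C\[C@@H]1OC(=O)[C@H](C)[C@]1(CO)OCOC | intermediate
28 | C9 aldehyde / C11 ketone (configuration unchanged) | C1C(=O)[C@H](O[Si](C)(C)C(C)(C)C)C=C[C@]1(C)[C@H](O[Si](C)(C)C(C)(C)C)CC/C(C)=C\[C@@H]1OC(=O)[C@H](C)[C@]1(C=O)OCOC | intermediate
29 | briarane skeleton: 9-hydroxy-11-ketone, 2,12-bis(OTBS), 8-OMOM; all centres as in 34 | O[C@@H]1[C@H]2C(=O)[C@H](O[Si](C)(C)C(C)(C)C)C=C[C@]2(C)[C@H](O[Si](C)(C)C(C)(C)C)CC/C(C)=C\[C@@H]2OC(=O)[C@H](C)[C@]21OCOC | intermediate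
30 | 9-acetate of 29 | CC(=O)O[C@@H]1[C@H]2C(=O)[C@H](O[Si](C)(C)C(C)(C)C)C=C[C@]2(C)[C@H](O[Si](C)(C)C(C)(C)C)CC/C(C)=C\[C@@H]2OC(=O)[C@H](C)[C@]21OCOC | intermediate
31 | 11α-hydroxy-11β-methyl compound, 9-OAc, 2,12-bis(OTBS), 8-OMOM; centres as in 34 | CC(=O)O[C@@H]1[C@H]2[C@](C)(O)[C@H](O[Si](C)(C)C(C)(C)C)C=C[C@]2(C)[C@H](O[Si](C)(C)C(C)(C)C)CC/C(C)=C\[C@@H]2OC(=O)[C@H](C)[C@]21OCOC | intermediate
32 | 2,12-diol, 9-OAc, 8-OMOM; centres as in 34 | CC(=O)O[C@@H]1[C@H]2[C@](C)(O)[C@H](O)C=C[C@]2(C)[C@H](O)CC/C(C)=C\[C@@H]2OC(=O)[C@H](C)[C@]21OCOC | intermediate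
33 | 2,9,12-triacetate 8-MOM ether; centres as in 34 | CC(=O)O[C@@H]1[C@H]2[C@](C)(O)[C@H](OC(C)=O)C=C[C@]2(C)[C@H](OC(C)=O)CC/C(C)=C\[C@@H]2OC(=O)[C@H](C)[C@]21OCOC | intermediate
34 | CNP0129620.2 (1S,2R,7S,8S,9R,10S,11S,12R,17R; 5Z) | CC(=O)O[C@@H]1[C@H]2[C@](C)(O)[C@H](OC(C)=O)C=C[C@]2(C)[C@H](OC(C)=O)CC/C(C)=C\[C@@H]2OC(=O)[C@H](C)[C@]21O | target

**Step count and risks**

Total: 24 steps (10 to iodide 13, 5 to aldehyde 20, the union, 8 to finish). Longest linear sequence: 19 steps (steps 1–10 and 16–24).

Steps most likely to fail: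

1. Step 16. The alkenyl group may transfer only sluggishly from copper to the hindered aldehyde, so that protonation of the alkenylcopper, thienyl transfer or a non-chelated addition competes. The fallback sets out from 13 and runs the same carbocupration, but the alkenylcopper is quenched with iodine and the (Z)-vinyl iodide F1 is isolated. Iodine–lithium exchange (t-BuLi, Et2O, −78 °C) and MgBr2·OEt2 then give the alkenylmagnesium bromide F2. Its chelation-controlled Grignard addition to the α-alkoxymethoxy aldehyde 20, followed by warming, closes the lactone and rejoins the route at 26.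

2. Step 19. Ring closure between two neopentyl carbons through a closed transition state may be slow and reversible, so that intermolecular aldol, ring opening or enolisation toward C12 with double-bond migration takes over. The fallback sets out from 28: TMSOTf/Et3N at −78 °C gives the C10 enol silane F3, and BF3·OEt2 at −78 °C under high dilution closes the ring by an intramolecular Mukaiyama aldol through an open transition state, with the aldolate captured irreversibly. Aqueous work-up frees the C9 hydroxyl and rejoins the route at 29.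

3. Step 21. The methyl nucleophile may attack the α face of the C11 ketone and give the C11 epimer, or the ketone may simply enolise. The fallback sets out from 30: methylenation with Cp2TiMe2 (toluene, 65 °C) gives the 11-methylene compound F4. Mukaiyama hydration (Mn(dpm)3, PhSiH3, O2, i-PrOH; then PPh3) puts hydrogen on the exocyclic carbon and oxygen on C11 from the face a nucleophile prefers, so the methyl group ends up on the opposite face to that from direct addition. The 1,1-disubstituted alkene should react before the hindered trisubstituted and 1,2-disubstituted ones, and the sequence rejoins the route at 31.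

**Further compounds**

F1 | step 16 | (Z)-vinyl iodide from iodination of alkenylcopper 24 | C1C2(OCCO2)[C@H](O[Si](C)(C)C(C)(C)C)C=C[C@]1(C)[C@H](O[Si](C)(C)C(C)(C)C)CC/C(C)=C\I
F2 | step 16 | (Z)-alkenylmagnesium bromide from F1 | C1C2(OCCO2)[C@H](O[Si](C)(C)C(C)(C)C)C=C[C@]1(C)[C@H](O[Si](C)(C)C(C)(C)C)CC/C(C)=C\[Mg]Br
F3 | step 19 | C10 trimethylsilyl enol ether of keto aldehyde 28 | C1=C(O[Si](C)(C)C)[C@H](O[Si](C)(C)C(C)(C)C)C=C[C@]1(C)[C@H](O[Si](C)(C)C(C)(C)C)CC/C(C)=C\[C@@H]1OC(=O)[C@H](C)[C@]1(C=O)OCOC
F4 | step 21 | 11-methylene analogue of 30 | CC(=O)O[C@@H]1[C@H]2C(=C)[C@H](O[Si](C)(C)C(C)(C)C)C=C[C@]2(C)[C@H](O[Si](C)(C)C(C)(C)C)CC/C(C)=C\[C@@H]2OC(=O)[C@H](C)[C@]21OCOC
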